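**Plan**
- Retrosynthetic cuts, in order: C12–C13 (butenolide onto a C12 borane), C9–C11 (vinyl onto a C9 enol triflate), C4–C18 (enolate methylation), and last C1–C10 together with C4–C5 in one [4+2] step.
- Enabling feature: ring B (C5–C10) carries methyls on C8 and C10 and oxygen or sp2 carbon at C6 and C9, so it is 2,6-dimethyl-1,4-benzoquinone; ring A (C1–C4 plus C5, C10) can be laid across its C5=C10 bond by a 2-silyloxy dienoate whose ester carbon becomes C19.
- Forward order: ring B is bought and ring A closes in the cycloaddition. The C2, C6 and C9 ketones are then all held as silyl enol ethers while C4 is methylated and C19 reduced. After unmasking and reduction the side chain is joined last, at C9 and then at C12.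
- Stereochemistry: C10 from the chiral Lewis acid; C4 from alkylation anti to the C10 methyl; C5 from protonation anti to the C10 methyl and C19; the equatorial 2α- and 6α-carbinols from dissolving-metal reduction.

Key step: step 2

Numbering: labdane numbering throughout (ring A = C1–C5, C10; ring B = C5–C10; C17 = methyl on C8; C18/C19 = α/β substituents on C4; C20 = methyl on C10; C11, C12 = tether; C13–C16 = butenolide). β is the face of the C10 methyl.

Assumption: the (R)-configured oxazaborolidinium ion is taken to expose the face of the bound quinone that gives the 10β-methyl enantiomer drawn below; if the sense is the reverse, the mirror-image catalyst is used and nothing else changes.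

**Step 1**
Reactants: 1 methyl (E)-4-oxopent-2-enoate
Product: 2 methyl (E)-4-(triisopropylsilyloxy)penta-2,4-dienoate
Conditions: TIPSOTf, Et3N, CH2Cl2, 0 °C
Reagents that add atoms: triisopropylsilyl trifluoromethanesulfonate, CC(C)[Si](OS(=O)(=O)C(F)(F)F)(C(C)C)C(C)C
Why: Soft enolisation with O-silylation of the methyl ketone can only remove a CH3 hydrogen, because the other α-carbon is vinylic, and leaves the (E)-enoate untouched, so the 2-silyloxy-1,3-diene should form as a single isomer.

**Step 2**
Reactants: 2 methyl (E)-4-(triisopropylsilyloxy)penta-2,4-dienoate; 3 2,6-dimethyl-1,4-benzoquinone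
Product: 4 cis-fused adduct, methyl 8,10-dimethyl-6,9-dioxo-2-(triisopropylsilyloxy)decalin-2,7-diene-4-carboxylate with 4α-CO2Me, 5β-H, 10β-CH3
Conditions: (R)-3,3-diphenyl-1-(o-tolyl)tetrahydro-1H,3H-pyrrolo[1,2-c][1,3,2]oxazaborole·HNTf2 (20 mol %), CH2Cl2, −78 → −40 °C
Reagents that add atoms: none
Why: The protonated oxazaborolidine sits on the C6 carbonyl of 3, the more basic and more open of the two (it lies between two CH groups and is fed by both β-methyls), so C10 becomes the electrophilic β-carbon, the silyloxy-activated CH2 terminus of 2 (C1) bonds to it and the ester-bearing terminus (C4) bonds to C5 in a concerted, asynchronous, endo [4+2] transition state, the closest known reaction type being the oxazaborolidinium-catalysed Diels–Alder reaction of 2-silyloxy-1,3-dienes with methyl-substituted 1,4-benzoquinones. Ring A closes as a six-membered ring by suprafacial [4+2] cycloaddition, both new bonds (C1–C10 and C4–C5) forming in the same step. C10 and C5 come out cis because the addition is suprafacial on the quinone C=C, and in one absolute sense because the aryl groups of the catalyst screen one face of the complexed C5=C10 bond while an α-C5–H···O contact fixes the quinone on boron; C4 follows from the (E)-geometry of the dienoate and the endo position of ring B, which puts the ester trans to H5 and the C10 methyl. The step needs C1-to-C10 regiochemistry, one enantioface and endo selectivity: the first two rest on the C6 carbonyl being the only one with α-hydrogens and β-methyls (the two C=C bonds of 3 are related by symmetry), the third on secondary overlap with the activated ene-dione. C4 and C5 are reset later, so only the C10 configuration and the connectivity have to be carried forward.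

**Step 3**
Reactants: 4 cis-fused adduct
Product: 5 dienol silyl ether, methyl 6-(tert-butyldimethylsilyloxy)-8,10-dimethyl-9-oxo-2-(triisopropylsilyloxy)decalin-2,5,7-triene-4α-carboxylate (10β-CH3)
Conditions: TBSOTf, Et3N, CH2Cl2, −78 → 0 °C
Reagents that add atoms: tert-butyldimethylsilyl trifluoromethanesulfonate, CC(C)(C)[Si](C)(C)OS(=O)(=O)C(F)(F)F
Why: Soft enolisation with O-silylation is regiospecific here because C5–H is the only α-hydrogen of the ene-dione (C10 is quaternary, C7 and C8 are sp2), so the C5=C6 silyl enol ether should form, masking the C6 ketone and deliberately erasing the cis-fused C5 centre for later resetting.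

**Step 4**
Reactants: 5 dienol silyl ether
Product: 6 tris(silyl enol ether): 2-OTIPS on C2=C3, 6-OTBS on C5=C6, 9-OSiEt3 on C8=C9, methyl 4α-carboxylate, 10β-CH3
Conditions: LiBH(s-Bu)3 (L-Selectride), THF, −78 °C; then Et3SiCl, −78 → 0 °C
Reagents that add atoms: chlorotriethylsilane, CC[Si](Cl)(CC)CC
Why: Conjugate (1,4) hydride reduction with enolate trapping should work because the bulky borohydride can only reach C7, the open β-carbon of the α-methyl enone (the C9 carbonyl is flanked by quaternary C10, and C5 is a fully substituted, donor-bearing enol-ether terminus), and O-silylation of the regiodefined C8=C9 enolate masks the third ketone.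

**Step 5**
Reactants: 6 tris(silyl enol ether)
Product: 7 C4-methylated ester (4α-CH3, 4β-CO2Me), otherwise as 6
Conditions: LiN(i-Pr)2, THF, −78 °C; then MeI, DMPU, −78 → −30 °C
Reagents that add atoms: iodomethane, CI
Why: Ester enolate C-alkylation: with all three ketones masked C4–H is the only acidic hydrogen, the cross-conjugated dienolate reacts at C4 because both γ-termini (C2, C6) carry silyloxy groups, and iodomethane should enter anti to the pseudoaxial C10 methyl (1,3 to C4 on the flattened ring A), placing CH3 α and the ester β.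

**Step 6**
Reactants: 7 C4-methylated ester
Product: 8 C19 alcohol (4α-CH3, 4β-CH2OH) with the three silyl enol ethers intact
Conditions: LiAlH4, Et2O, 0 °C → rt
Reagents that add atoms: none
Why: Hydride reduction of the neopentyl methyl ester to the primary alcohol is standard, and silyl enol ethers do not react with LiAlH4 at this temperature.

**Step 7**
Reactants: 8 C19 alcohol
Product: 9 19-hydroxy-2,6,9-trione, trans-fused (5α-H, 10β-CH3, 4α-CH3; C8 either epimer)
Conditions: Bu4NF, AcOH, THF, 0 °C → rt
Reagents that add atoms: none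
Why: Fluoride-induced cleavage of the three silyl enol ethers with ketonisation should give the trione, C5 being protonated from the α-face because the β-face of the C5=C6 enol carries the C10 methyl and C19 in a syn-axial array, which gives the trans ring fusion that is also expected to be the more stable one once C4 is quaternary, while the C8 epimer formed is of no consequence.

**Step 8**
Reactants: 9 19-hydroxy-2,6,9-trione
Product: 10 2α,6α,9,19-tetraol (5α-H; C8 and C9 either epimer)
Conditions: Li, NH3(l), THF, EtOH, −78 → −33 °C; then NH4Cl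
Reagents that add atoms: none
Why: Dissolving-metal ketone reduction passes through ketyl and carbanion intermediates that are protonated to the thermodynamically preferred equatorial carbinols, so C2 and C6 should become 2α-OH and 6α-OH (their axial β positions are syn-axial to the C10 methyl and C19), the opposite of what small hydrides give on this β-shielded trans-decalin, and the hindered C9 ketone is reduced as well and re-oxidised in step 10.

**Step 9**
Reactants: 10 tetraol
Product: 11 2α,6α,19-tris(triethylsilyloxy)-9-ol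
Conditions: Et3SiCl (3.3 equiv), imidazole, DMF, −20 → 0 °C
Reagents that add atoms: chlorotriethylsilane, CC[Si](Cl)(CC)CC
Why: Rate-controlled silylation (primary C19–OH > equatorial C2–OH > C6–OH ≫ C9–OH) should leave only the C9 carbinol free, since it lies between quaternary C10 and the methyl-bearing C8.

**Step 10**
Reactants: 11 tris(silyl ether) 9-ol
Product: 12 2α,6α,19-tris(triethylsilyloxy)-9-one
Conditions: Dess–Martin periodinane, pyridine, CH2Cl2, 0 °C → rt
Reagents that add atoms: none
Why: Dess–Martin oxidation of the single free, hindered secondary alcohol restores the C9 ketone under buffered conditions that spare the silyl ethers.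

**Step 11**
Reactants: 12 9-ketone
Product: 13 C9 enol triflate, 2α,6α,19-tris(triethylsilyloxy)-8-en-9-yl trifluoromethanesulfonate
Conditions: KN(SiMe3)2, THF, −78 → −20 °C; then PhNTf2, → rt
Reagents that add atoms: N-phenylbis(trifluoromethanesulfonimide), O=S(=O)(N(c1ccccc1)S(=O)(=O)C(F)(F)F)C(F)(F)F
Why: Enolate O-triflation: C10 is quaternary, so the potassium enolate can form only toward C8 (both C8 epimers converge) and the triflimide should give the tetrasubstituted C8=C9 enol triflate.

**Step 12**
Reactants: 13 C9 enol triflate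
Product: 14 9-vinyl-8-ene (C11=C12 on C9), tris(triethylsilyl) ether
Conditions: Bu3SnCH=CH2, Pd(PPh3)4 (5 mol %), LiCl, THF, 65 °C
Reagents that add atoms: tributyl(vinyl)stannane, C=C[Sn](CCCC)(CCCC)CCCC
Why: Stille coupling of the enol triflate (oxidative addition to zerovalent palladium, chloride-assisted transfer of the small vinyl group from tin, reductive elimination), well known for 2,6,6-trisubstituted cyclohexenyl triflates, forms C9–C11.

**Step 13**
Reactants: 14 9-vinyl-8-ene; 15 4-bromofuran-2(5H)-one
Product: 17 2α,6α,19-tris(triethylsilyl) ether of the target, via B-alkyl-9-BBN borane 16 (not isolated)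
Conditions: 9-BBN, THF, 0 °C → rt; then 15, PdCl2(dppf) (5 mol %), AsPh3, Cs2CO3, DMF/H2O, rt
Reagents that add atoms: 9-borabicyclo[3.3.1]nonane (9-BBN-H), B1C2CCCC1CCC2 (its boron bicycle is carried only in 16; of this reagent only hydrogen remains in 17)
Why: Anti-Markovnikov hydroboration of the monosubstituted vinyl group by 9-BBN (the tetrasubstituted C8=C9 bond is inert) followed by B-alkyl Suzuki–Miyaura coupling with the β-bromo enoate unit of 15 (fast oxidative addition, base-assisted alkyl transfer from boron, the dppf ligand suppressing β-hydride loss) forms C12–C13 and brings in the intact butenolide.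

**Step 14**
Reactants: 17 tris(triethylsilyl) ether
Product: 18 target, 2α,6α,19-trihydroxylabda-8,13-dien-15,16-olide
Conditions: HF·pyridine, pyridine, THF, 0 °C → rt
Reagents that add atoms: none
Why: Fluoride-mediated cleavage of the three triethylsilyl ethers should free the triol, the base-sensitive butenolide and the tetrasubstituted alkene being stable to buffered HF.

**Compound list**
1 | methyl (E)-4-oxopent-2-enoate | CC(=O)/C=C/C(=O)OC | starting material
2 | methyl (E)-4-(triisopropylsilyloxy)penta-2,4-dienoate | C=C(O[Si](C(C)C)(C(C)C)C(C)C)/C=C/C(=O)OC | intermediate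
3 | 2,6-dimethyl-1,4-benzoquinone | CC1=CC(=O)C=C(C)C1=O | starting material
4 | cis-fused adduct (4α-CO2Me, 5β-H, 10β-CH3; 2-OTIPS on C2=C3; C7=C8 ene-dione) | CC=1C(=O)[C@@]2(C)CC(O[Si](C(C)C)(C(C)C)C(C)C)=C[C@@H](C(=O)OC)[C@H]2C(=O)C=1 | intermediate
5 | dienol silyl ether (6-OTBS on C5=C6, C7=C8–C9=O enone, 2-OTIPS, 4α-CO2Me, 10β-CH3) | CC=1C(=O)[C@@]2(C)CC(O[Si](C(C)C)(C(C)C)C(C)C)=C[C@@H](C(=O)OC)C2=C(O[Si](C)(C)C(C)(C)C)C=1 | intermediate
6 | tris(silyl enol ether) (2-OTIPS, 6-OTBS, 9-OSiEt3; 4α-CO2Me) | CC1=C(O[Si](CC)(CC)CC)[C@@]2(C)CC(O[Si](C(C)C)(C(C)C)C(C)C)=C[C@@H](C(=O)OC)C2=C(O[Si](C)(C)C(C)(C)C)C1 | intermediate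
7 | C4-methylated ester (4α-CH3, 4β-CO2Me) | CC1=C(O[Si](CC)(CC)CC)[C@@]2(C)CC(O[Si](C(C)C)(C(C)C)C(C)C)=C[C@](C)(C(=O)OC)C2=C(O[Si](C)(C)C(C)(C)C)C1 | intermediate
8 | C19 alcohol (4α-CH3, 4β-CH2OH), tris(silyl enol ether) | CC1=C(O[Si](CC)(CC)CC)[C@@]2(C)CC(O[Si](C(C)C)(C(C)C)C(C)C)=C[C@](C)(CO)C2=C(O[Si](C)(C)C(C)(C)C)C1 | intermediate
9 | 19-hydroxy-2,6,9-trione, trans-fused (5α-H; C8 either epimer) | CC1C(=O)[C@@]2(C)CC(=O)C[C@](C)(CO)[C@@H]2C(=O)C1 | intermediate
10 | 2α,6α,9,19-tetraol (C8, C9 either epimer) | CC1C(O)[C@@]2(C)C[C@@H](O)C[C@](C)(CO)[C@@H]2[C@@H](O)C1 | intermediate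
11 | 2α,6α,19-tris(triethylsilyloxy)-9-ol | CC1C(O)[C@@]2(C)C[C@@H](O[Si](CC)(CC)CC)C[C@](C)(CO[Si](CC)(CC)CC)[C@@H]2[C@@H](O[Si](CC)(CC)CC)C1 | intermediate
12 | 2α,6α,19-tris(triethylsilyloxy)-9-one | CC1C(=O)[C@@]2(C)C[C@@H](O[Si](CC)(CC)CC)C[C@](C)(CO[Si](CC)(CC)CC)[C@@H]2[C@@H](O[Si](CC)(CC)CC)C1 | intermediate
13 | C9 enol triflate (C8=C9) | CC1=C(OS(=O)(=O)C(F)(F)F)[C@@]2(C)C[C@@H](O[Si](CC)(CC)CC)C[C@](C)(CO[Si](CC)(CC)CC)[C@@H]2[C@@H](O[Si](CC)(CC)CC)C1 | intermediate
14 | 9-vinyl-8-ene | CC1=C(C=C)[C@@]2(C)C[C@@H](O[Si](CC)(CC)CC)C[C@](C)(CO[Si](CC)(CC)CC)[C@@H]2[C@@H](O[Si](CC)(CC)CC)C1 | intermediate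
15 | 4-bromofuran-2(5H)-one | BrC1=CC(=O)OC1 | starting material
16 | B-alkyl-9-BBN borane (C9–CH2CH2–B) | CC1=C(CCB3C4CCCC3CCC4)[C@@]2(C)C[C@@H](O[Si](CC)(CC)CC)C[C@](C)(CO[Si](CC)(CC)CC)[C@@H]2[C@@H](O[Si](CC)(CC)CC)C1 | intermediate
17 | tris(triethylsilyl) ether of the target | CC1=C(CCC3=CC(=O)OC3)[C@@]2(C)C[C@@H](O[Si](CC)(CC)CC)C[C@](C)(CO[Si](CC)(CC)CC)[C@@H]2[C@@H](O[Si](CC)(CC)CC)C1 | intermediate
18 | 2α,6α,19-trihydroxylabda-8,13-dien-15,16-olide | CC1=C(CCC2=CC(=O)OC2)[C@@]2(C)C[C@@H](O)C[C@](C)(CO)[C@@H]2[C@@H](O)C1 | target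

**Step count**
Total: 14 steps. Longest linear sequence: 14 steps (1 → 18); 3 and 15 are bought.

**Steps most likely to fail**

Step 2. The ester carbonyl of the diene may compete with the quinone for the boron cation, so that turnover slows and enantiofacial control is lost. In that case 2 and 3 would be combined with BF3·OEt2 (1 equiv, CH2Cl2, −78 °C). This achiral acid binds the same C6 carbonyl and should give the same regio- and endo-isomer, but as a racemate: 4 accompanied by its mirror image, the enantiomeric adduct F1. Preparative chromatography on a chiral stationary phase would then separate 4 from F1. This fallback sets out from 2 and 3 and returns to the route at 4.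

Step 4. Hydride may add 1,2 or over-reduce, or O-silylation of the hindered boron-bound enolate may stay incomplete. The ketones would then be masked by another path that sets out from 4. Zn dust in AcOH/THF at 0 °C should saturate C7=C8 of the ene-dione to give the cis-fused saturated 6,9-dione F2. DBU in CH2Cl2 should epimerise C5 to the trans-fused 6,9-dione F3. TBSOTf (2.5 equiv) and Et3N should convert both ketones into the conjugated 6,9-bis(silyloxy)-6,8-diene F4. LiN(i-Pr)2 then MeI should methylate C4 anti to the now axial C10 methyl of the trans-decalin to give the methylated ester F5. LiAlH4 should give the C19 alcohol F6, and Bu4NF/AcOH should unmask the three ketones. This fallback returns to the route at 9.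

Step 9. Site selectivity among the four hydroxyls may be lost (silylation reaching C9, or stopping short of C6). Discrimination would then be moved to acylation, setting out from 10. Ac2O in pyridine at 0 °C → rt without an acylation catalyst should give the 2α,6α,19-triacetate F7 with the neopentyl-type C9–OH untouched. Dess–Martin oxidation should give the 9-keto triacetate F8. K2CO3 in MeOH should give the 2α,6α,19-trihydroxy-9-ketone F9, which is silylated on all three hydroxyls with Et3SiCl/imidazole. This fallback returns to the route at 12.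

**Further compounds**
F1 | step 2 | mirror image of adduct 4 (4β-CO2Me, 5α-H, 10α-CH3) | CC=1C(=O)[C@]2(C)CC(O[Si](C(C)C)(C(C)C)C(C)C)=C[C@H](C(=O)OC)[C@@H]2C(=O)C=1
F2 | step 4 | cis-fused saturated 6,9-dione (5β-H, 10β-CH3, 4α-CO2Me, 2-OTIPS on C2=C3; C8 either epimer) | CC1C(=O)[C@@]2(C)CC(O[Si](C(C)C)(C(C)C)C(C)C)=C[C@@H](C(=O)OC)[C@H]2C(=O)C1
F3 | step 4 | trans-fused saturated 6,9-dione (5α-H) | CC1C(=O)[C@@]2(C)CC(O[Si](C(C)C)(C(C)C)C(C)C)=C[C@@H](C(=O)OC)[C@@H]2C(=O)C1
F4 | step 4 | 6,9-bis(tert-butyldimethylsilyloxy)-6,8-diene, 2-OTIPS, methyl 4α-carboxylate, 5α-H | CC1=C(O[Si](C)(C)C(C)(C)C)[C@@]2(C)CC(O[Si](C(C)C)(C(C)C)C(C)C)=C[C@@H](C(=O)OC)[C@@H]2C(O[Si](C)(C)C(C)(C)C)=C1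
F5 | step 4 | C4-methylated ester of F4 (4α-CH3, 4β-CO2Me) | CC1=C(O[Si](C)(C)C(C)(C)C)[C@@]2(C)CC(O[Si](C(C)C)(C(C)C)C(C)C)=C[C@](C)(C(=O)OC)[C@@H]2C(O[Si](C)(C)C(C)(C)C)=C1
F6 | step 4 | C19 alcohol from F5 | CC1=C(O[Si](C)(C)C(C)(C)C)[C@@]2(C)CC(O[Si](C(C)C)(C(C)C)C(C)C)=C[C@](C)(CO)[C@@H]2C(O[Si](C)(C)C(C)(C)C)=C1
F7 | step 9 | 2α,6α,19-triacetate of tetraol 10 (9-OH free) | CC1C(O)[C@@]2(C)C[C@@H](OC(C)=O)C[C@](C)(COC(C)=O)[C@@H]2[C@@H](OC(C)=O)C1
F8 | step 9 | 9-keto 2α,6α,19-triacetate | CC1C(=O)[C@@]2(C)C[C@@H](OC(C)=O)C[C@](C)(COC(C)=O)[C@@H]2[C@@H](OC(C)=O)C1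
F9 | step 9 | 2α,6α,19-trihydroxy-9-ketone | CC1C(=O)[C@@]2(C)C[C@@H](O)C[C@](C)(CO)[C@@H]2[C@@H](O)C1
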